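Assumption: allylmagnesium bromide, Me3Al, iPrMgCl, O2 and the catalysts are treated as reagents and carry no compound number; locants for bicyclic compounds are azulene locants (C8a = methyl-bearing ring-fusion carbon, C3 = isopropyl carbinol, C4 = ester carbon, C7 = allylic carbinol).

**Retrosynthetic overview**
1. Target 14 ⇐ hydroxy hydroperoxide 10 + vanillin acetate 11: the ester C–O bond is made last by a peroxide-tethered redox esterification (new), which also unveils the C7 alcohol.
2. 10 ⇐ jaeschkeanadiol 9 by a Schenck ene reaction with O2, which forms the C7–O bond and moves the alkene.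
3. 9 ⇐ diene diol 8 by ring-closing metathesis; the seven-membered ring is formed last.
4. 8 ⇐ aldol 7 by isopropyl addition; 7 ⇐ enone 3 + Me3Al + aldehyde 5 by asymmetric conjugate addition/aldol.
5. The five-membered ring is bought (3-ethoxycyclopentenone 1); no other ring is made.

**Route**

Step 1
Reactants: 1 3-ethoxycyclopent-2-en-1-one
Product: 3 3-(prop-2-en-1-yl)cyclopent-2-en-1-one, via bromomagnesium alkoxide adduct 2 (not isolated)
Conditions: allylMgBr (1.2 equiv), THF, −78 to 0 °C; then 1 M HCl, 0 °C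
Reagents that add atoms: allylmagnesium bromide C=CC[Mg]Br; water O
Why: 1,2-addition of the Grignard reagent to the vinylogous ester, then acid hydrolysis with carbonyl transposition (Stork–Danheiser sequence); no stereocentre is formed.

Step 2
Reactants: 4 3-methylbut-3-en-1-ol
Product: 5 3-methylbut-3-enal
Conditions: Dess–Martin periodinane (1.1 equiv), CH2Cl2, 0 °C to rt; used cold as a crude solution
Reagents that add atoms: none
Why: Dess–Martin oxidation under non-basic conditions gives the β,γ-unsaturated aldehyde without isomerisation to the conjugated enal.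

Step 3
Reactants: 3 3-(prop-2-en-1-yl)cyclopent-2-en-1-one; 5 3-methylbut-3-enal
Product: 7 (2S,3R)-2-[(1S)-1-hydroxy-3-methylbut-3-en-1-yl]-3-methyl-3-(prop-2-en-1-yl)cyclopentan-1-one, via dimethylaluminium enolate 6 (not isolated)
Conditions: Me3Al (1.3 equiv), copper thiophene-2-carboxylate Cu(O2CC4H3S) (2 mol %), chiral BINOL-derived phosphoramidite L* (4 mol %, enantiomer chosen to give the R centre), Et2O, −30 °C; then 5 (1.5 equiv), −78 °C; aq. potassium sodium tartrate (KNaC4H4O6)
Reagents that add atoms: trimethylaluminium C[Al](C)C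
Why: Copper-catalysed asymmetric conjugate addition sets the R quaternary carbon under ligand control; the regiodefined (E)-aluminium enolate then undergoes a Zimmerman–Traxler aldol that gives the anti (2S,1′S) pair, with the aldehyde entering anti to the larger allyl group (modest preference, about 3:1 expected, minor epimer removed by chromatography).

Step 4
Reactants: 7 (2S,3R)-2-[(1S)-1-hydroxy-3-methylbut-3-en-1-yl]-3-methyl-3-(prop-2-en-1-yl)cyclopentan-1-one
Product: 8 (1R,2S,3R)-2-[(1S)-1-hydroxy-3-methylbut-3-en-1-yl]-3-methyl-1-(propan-2-yl)-3-(prop-2-en-1-yl)cyclopentan-1-ol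
Conditions: iPrMgCl (3 equiv), LaCl3·2LiCl (1.1 equiv), THF, 0 °C; aqueous work-up
Reagents that add atoms: isopropylmagnesium chloride CC(C)[Mg]Cl
Why: Lanthanum-promoted Grignard 1,2-addition to the chelated β-alkoxy ketone suppresses enolisation and retro-aldol; the nucleophile enters anti to the adjacent C2 side chain, so the new hydroxyl is cis to it (R carbinol).

Step 5
Reactants: 8 (1R,2S,3R)-2-[(1S)-1-hydroxy-3-methylbut-3-en-1-yl]-3-methyl-1-(propan-2-yl)-3-(prop-2-en-1-yl)cyclopentan-1-ol
Product: 9 (3R,3aS,4S,8aR)-6,8a-dimethyl-3-(propan-2-yl)-1,2,3,3a,4,5,8,8a-octahydroazulene-3,4-diol (jaeschkeanadiol)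
Conditions: second-generation Hoveyda–Grubbs catalyst RuCl2(H2IMes)(=CH-C6H4-2-OiPr) (5 mol %), CH2Cl2 (5 mM), 40 °C
Reagents that add atoms: none
Why: Ring-closing metathesis of the allyl and methallyl groups closes the trans-fused cycloheptene with a trisubstituted alkene and loss of ethene; no stereocentre is touched.

Step 6
Reactants: 9 jaeschkeanadiol
Product: 10 (3R,3aS,4S,7S,8aR)-7-hydroperoxy-6,8a-dimethyl-3-(propan-2-yl)-1,2,3,3a,4,7,8,8a-octahydroazulene-3,4-diol
Conditions: O2, meso-tetraphenylporphyrin (1 mol %), white LED, CH2Cl2, −20 °C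
Reagents that add atoms: dioxygen O=O
Why: Schenck ene reaction: singlet oxygen bonds to the less substituted alkene carbon C7 from the face opposite the angular methyl and removes the cis ring hydrogen at C5 (cis effect), with the C4 hydroxyl on the same face expected to hydrogen-bond the perepoxide and steer abstraction to C5; this sets C7 as S and moves the alkene to C5=C6.

Step 7
Reactants: 10 (3R,3aS,4S,7S,8aR)-7-hydroperoxy-6,8a-dimethyl-3-(propan-2-yl)-1,2,3,3a,4,7,8,8a-octahydroazulene-3,4-diol; 11 4-formyl-2-methoxyphenyl acetate (vanillin acetate)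
Product: 14 (3R,3aS,4S,7S,8aR)-3,7-dihydroxy-6,8a-dimethyl-3-(propan-2-yl)-1,2,3,3a,4,7,8,8a-octahydroazulen-4-yl 4-hydroxy-3-methoxybenzoate (target), via bridged peroxyacetal 12 (not isolated), via O-acetyl ester 13 (not isolated)
Conditions: 11 (1.2 equiv), CSA (10 mol %), 4 Å molecular sieves, CH2Cl2, 0 °C; then DBU (1.5 equiv), 0 °C to rt; then pyrrolidine (3 equiv), MeOH, 0 °C
Reagents that add atoms: none
Why: Proposed new method: peroxide-tethered redox esterification. Acid-catalysed condensation of the aldehyde with the cis-disposed C7 hydroperoxide and C4 hydroxyl gives a bridged peroxyacetal C4–O–CH(Ar)–O–O–C7, the 1,4-homologue of 1,2,4-trioxane formation from hydroxy hydroperoxides. Amine base then removes the acidic acetal C–H and breaks the O–O bond in a Kornblum–DeLaMare-type E1cB fragmentation; the closest known reactions are the amine-induced fragmentation of ozonides and the dehydration of α-alkoxy hydroperoxides to esters. The acetal carbon becomes the ester carbonyl on the C4 oxygen and the peroxide oxygen on C7 is left as the free alcohol with retention, so the site of acylation is fixed by which oxygen was the peroxide and no stereocentre is touched. Pyrrolidine finally removes the phenol acetate by aminolysis.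

**Compound list**
1 | 3-ethoxycyclopent-2-en-1-one | CCOC1=CC(=O)CC1 | starting material
2 | bromomagnesium 3-ethoxy-1-(prop-2-en-1-yl)cyclopent-2-en-1-olate | CCOC1=CC(CC=C)(O[Mg]Br)CC1 | intermediate
3 | 3-(prop-2-en-1-yl)cyclopent-2-en-1-one | C=CCC1=CC(=O)CC1 | intermediate
4 | 3-methylbut-3-en-1-ol | CC(=C)CCO | starting material
5 | 3-methylbut-3-enal | CC(=C)CC=O | intermediate
6 | dimethylaluminium (R)-3-methyl-3-(prop-2-en-1-yl)cyclopent-1-en-1-olate | C[Al](C)OC1=C[C@@](C)(CC=C)CC1 | intermediate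
7 | (2S,3R)-2-[(1S)-1-hydroxy-3-methylbut-3-en-1-yl]-3-methyl-3-(prop-2-en-1-yl)cyclopentan-1-one | O[C@@H](CC(C)=C)[C@@H]1[C@@](C)(CC=C)CCC1=O | intermediate
8 | (1R,2S,3R)-2-[(1S)-1-hydroxy-3-methylbut-3-en-1-yl]-3-methyl-1-(propan-2-yl)-3-(prop-2-en-1-yl)cyclopentan-1-ol | O[C@@H](CC(C)=C)[C@@H]1[C@@](C)(CC=C)CC[C@@]1(O)C(C)C | intermediate
9 | (3R,3aS,4S,8aR)-6,8a-dimethyl-3-(propan-2-yl)-1,2,3,3a,4,5,8,8a-octahydroazulene-3,4-diol (jaeschkeanadiol) | O[C@H]1CC(C)=CC[C@@]2(C)CC[C@@](O)(C(C)C)[C@H]12 | intermediate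
10 | (3R,3aS,4S,7S,8aR)-7-hydroperoxy-6,8a-dimethyl-3-(propan-2-yl)-1,2,3,3a,4,7,8,8a-octahydroazulene-3,4-diol | O[C@H]1C=C(C)[C@@H](OO)C[C@@]2(C)CC[C@@](O)(C(C)C)[C@H]12 | intermediate
11 | 4-formyl-2-methoxyphenyl acetate (vanillin acetate) | CC(=O)Oc1ccc(C=O)cc1OC | starting material
12 | bridged peroxyacetal of 10 with 11 (C4–O–CH(Ar)–O–O–C7, Ar = 4-acetoxy-3-methoxyphenyl; acetal carbon configuration not fixed, other centres as in 10) | CC(=O)Oc1ccc(cc1OC)C1O[C@H]2C=C(C)[C@@H](OO1)C[C@@]3(C)CC[C@@](O)(C(C)C)[C@H]23 | intermediate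
13 | (3R,3aS,4S,7S,8aR)-3,7-dihydroxy-6,8a-dimethyl-3-(propan-2-yl)-1,2,3,3a,4,7,8,8a-octahydroazulen-4-yl 4-acetoxy-3-methoxybenzoate | CC(=O)Oc1ccc(cc1OC)C(=O)O[C@H]1C=C(C)[C@@H](O)C[C@@]2(C)CC[C@@](O)(C(C)C)[C@H]12 | intermediate
14 | (3R,3aS,4S,7S,8aR)-3,7-dihydroxy-6,8a-dimethyl-3-(propan-2-yl)-1,2,3,3a,4,7,8,8a-octahydroazulen-4-yl 4-hydroxy-3-methoxybenzoate | COc1cc(C(=O)O[C@H]2C=C(C)[C@@H](O)C[C@@]3(C)CC[C@@](O)(C(C)C)[C@H]23)ccc1O | target

**Step count and risks**

Total steps: 7. Longest linear sequence: 6 (steps 1, 3, 4, 5, 6, 7).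

Three steps most likely to fail:

Step 3 (conjugate addition/aldol). The facial preference at the enolate carbon (methyl against allyl) is small, and aldehyde 5 can enolise or isomerise in the organoaluminium medium. The fallback sets out from 3 and comes back at 7. The conjugate methylation is run alone and the aluminium enolate is quenched with TMSOTf/Et3N to isolate trimethylsilyl enol ether F1. F1 is cleaved with MeLi (THF, 0 °C) to the regiodefined lithium enolate, which is transmetalated with ZnCl2 and treated with 5 at −78 °C in a separate Zimmerman–Traxler aldol. This decouples the aldol from the aluminium chemistry; it gives 7 after chromatography of the epimers.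

Step 6 (Schenck ene). Oxygen may instead bond at C6 with abstraction at C8, or react on the other face. The fallback sets out from 9 and comes back at 13, using an E1cB epoxide opening whose regiochemistry is fixed. mCPBA (NaHCO3, CH2Cl2, 0 °C) gives the 6,7-epoxide F2 on the face opposite the angular methyl. Dess–Martin oxidation of the C4 alcohol and DBU open the β,γ-epoxy ketone to the 7-hydroxy enone F3. TBSCl/imidazole gives the C7 silyl ether F4. Hydroxyl-directed anti reduction with Me4NBH(OAc)3 (MeCN/AcOH, −20 °C; Evans–Saksena) gives the C4 alcohol F5. Acylation with 4-acetoxy-3-methoxybenzoyl chloride (DMAP, Et3N) gives the ester F6, and HF·pyridine removes the silyl group to give 13. 13 is deacetylated with pyrrolidine as in the last operation of step 7.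

Step 7 (proposed new step). The eight-membered peroxyacetal may not close; the tertiary C3 hydroxyl may form a 1,3-dioxane with the C4 hydroxyl instead; or base may remove the C7 hydrogen and give the enone. The fallback uses only known chemistry, sets out from 9 and comes back at 13. Steglich esterification of 9 with 4-acetoxy-3-methoxybenzoic acid (DCC, DMAP, CH2Cl2) gives the C4 ester F7. Schenck ene reaction (O2, meso-tetraphenylporphyrin, light, CH2Cl2) gives the C7 hydroperoxide F8, which PPh3 reduces to 13. Pyrrolidine/MeOH then gives 14.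

**Further compounds**
F1 | step 3 | (R)-trimethyl{[3-methyl-3-(prop-2-en-1-yl)cyclopent-1-en-1-yl]oxy}silane | C[Si](C)(C)OC1=C[C@@](C)(CC=C)CC1
F2 | step 6 | 6,7-epoxide of 9 (epoxide oxygen anti to the angular methyl, cis to the C4 hydroxyl; other centres as in 9) | O[C@H]1C[C@@]2(C)O[C@H]2C[C@@]3(C)CC[C@@](O)(C(C)C)[C@H]13
F3 | step 6 | 3,7-dihydroxy-6,8a-dimethyl-3-(propan-2-yl)-2,3,3a,7,8,8a-hexahydroazulen-4(1H)-one (7S; other centres as in 14) | O=C1C=C(C)[C@@H](O)C[C@@]2(C)CC[C@@](O)(C(C)C)[C@H]12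
F4 | step 6 | 7-O-tert-butyldimethylsilyl ether of F3 | O=C1C=C(C)[C@@H](O[Si](C)(C)C(C)(C)C)C[C@@]2(C)CC[C@@](O)(C(C)C)[C@H]12
F5 | step 6 | 7-(tert-butyldimethylsilyloxy)-6,8a-dimethyl-3-(propan-2-yl)-1,2,3,3a,4,7,8,8a-octahydroazulene-3,4-diol (centres as in 14) | O[C@H]1C=C(C)[C@@H](O[Si](C)(C)C(C)(C)C)C[C@@]2(C)CC[C@@](O)(C(C)C)[C@H]12
F6 | step 6 | 4-O-(4-acetoxy-3-methoxybenzoyl) ester of F5 | CC(=O)Oc1ccc(cc1OC)C(=O)O[C@H]1C=C(C)[C@@H](O[Si](C)(C)C(C)(C)C)C[C@@]2(C)CC[C@@](O)(C(C)C)[C@H]12
F7 | step 7 | (3R,3aS,4S,8aR)-3-hydroxy-6,8a-dimethyl-3-(propan-2-yl)-1,2,3,3a,4,5,8,8a-octahydroazulen-4-yl 4-acetoxy-3-methoxybenzoate | CC(=O)Oc1ccc(cc1OC)C(=O)O[C@H]1CC(C)=CC[C@@]2(C)CC[C@@](O)(C(C)C)[C@H]12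
F8 | step 7 | 7-hydroperoxide of 13 (hydroperoxy in place of the C7 hydroxyl, centres as in 13) | CC(=O)Oc1ccc(cc1OC)C(=O)O[C@H]1C=C(C)[C@@H](OO)C[C@@]2(C)CC[C@@](O)(C(C)C)[C@H]12
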